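A percentage point here is a hundredth of the two substrates charged together, so the left-handed substrate L starts at 50.0 %, which is the ceiling on what it can lose.

all flasks: left-handed substrate 0.037 M; right-handed substrate 0.037 M; precatalyst 0.22 mM
- Thursday's: reagent 0.020 M; run made earlier
- Sunday's: reagent 0.031 M; run made earlier
- flask: reagent 0.0407 M; time 30 h

| run | time / h | right-handed substrate / % | left-handed substrate / % |
|---|---|---|---|
| Thursday's | 1.50 | 48.9 | 48.4 |
| Thursday's | 5.00 | 50.7 | 43.1 |
| Thursday's | 8.00 | 48.3 | 37.5 |
| Thursday's | 12.0 | 45.5 | 35.0 |
| Thursday's | 20.0 | 48.7 | 32.7 |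
| Sunday's | 1.33 | 49.6 | 48.9 |
| Sunday's | 2.50 | 50.9 | 44.6 |
| Sunday's | 5.00 | 49.9 | 38.8 |
| Sunday's | 10.0 | 47.8 | 32.6 |
| Sunday's | 20.0 | 48.7 | 26.1 |

(readings scatter by 1 percentage point)

* whether the excess of right-handed substrate over left-handed substrate among what is left of the two reaches 90 % by 30 h (no / yes)
* the highest excess of right-handed substrate over left-handed substrate among what is left of the two up to 30 h

- free catalyst is single-handed; left-handed substrate and right-handed substrate are mirror images of each other, charged as a racemate, each of them at the stated concentration
- the numbers in the tables scatter with a standard deviation of 1 percentage point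

1. This is a kinetic resolution. The readings of the right-handed substrate S stay near their start, so I reckon L first and treat S as a correction.
2. For a reagent charge c, I take the loss of L by a given time as the ceiling times c/(c + b). Here b is the half-loss charge, the charge at which this curve stands at half the ceiling.
3. At 20.0 h, Thursday's readings give b = 0.0378 M and Sunday's 0.0339 M, so I use their mean, 0.0358 M.
4. S has lost 6.31 % as much as L in these readings, and I keep that ratio.
5. The weak link is time. At 12.0 h Thursday's run gave 0.0467 M, more than its later value, and at 10.0 h Sunday's gave 0.0581 M, also more than its later value.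
6. I continue each run in a straight line against 1/t to 30 h. The drops are 0.00443 M and 0.00808 M, so the half-loss charge at that time is 0.0296 M.
7. For the flask, L loses 29.0 % and keeps 21.0 %, while S keeps 48.2 %. I put the top at the end, at (S − L)/(S + L) = 39.2 %, well short of 90 %.

The forecast also says no, but it puts the top higher than mine, at 46 % (range 39 % to 54 %), holding that “Rates scale roughly with reagent”.

The flask gives no and a top of 37.4 %.

    reagent + catalyst intermediate B → free catalyst + right-handed product (k = 120 M⁻¹ min⁻¹)
    free catalyst + left-handed substrate ⇌ catalyst intermediate A (K = 63.0 M⁻¹, k = 410 M⁻¹ min⁻¹)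
    free catalyst + right-handed substrate ⇌ catalyst intermediate B (K = 7.80 M⁻¹, k = 670 M⁻¹ min⁻¹)
    2 free catalyst → spent catalyst A (k = 280 M⁻¹ min⁻¹)
    precatalyst ⇌ free catalyst (K = 9.70, k = 0.00100 min⁻¹)
    reagent + catalyst intermediate A → free catalyst + left-handed product (k = 330 M⁻¹ min⁻¹)
    free catalyst → spent catalyst B (k = 0.0460 min⁻¹)

At 30.0 h the flask holds L at 20.8 %, close to my 21.0 %, and S at 45.7 %, less than my 48.2 %. The neighbouring flask, charged with 0.024 M of reagent, takes the same half-loss charge. It reckons to L 27.6 %, S 48.6 % and an excess of 27.6 %. That flask holds L 27.6 % and S 47.8 %, and its top is 26.8 %.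

(The runs are calculated for substances that don't exist, and the scatter is random.)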